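**Plan**

- Cuts: first the two C–prenyl bonds C3a–CH2 and C7–CH2, which re-aromatises the dienone ring to an acylphloroglucinol-type 2,3-dihydrobenzofuran. Then, inside the furan, O1–C2 is exchanged for O1–C(CH3)2, which leads back to a 3-hydroxy-2,2-dimethylchromane. Then C3–O (chromene epoxide), the pyran ring (aryl propargyl ether) and the aryl ketone (phloroglucinol).
- Enabling feature: the ring O1–C2–C3–C3a–C7a carries on C2 the tertiary carbinol carbon C(CH3)2OH. It is therefore the 1,2-oxygen-shift isomer of the pyran O1–C(CH3)2–C3–C4–C4a–C8a with a leaving group on C3. O1 sits β to that secondary carbon and leaves a tertiary one, so an oxiranium ion captured by water at the tertiary carbon contracts pyran to furan.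
- Forward order: acylate the arene, build the pyran (propargyl Claisen, oxa-6π), epoxidise and hydrogenolyse to the (3R)-chromanol, contract to the furan, then form the cyclohexadienone by double C-prenylation.
- Stereochemistry: C2 (S) comes from the Jacobsen epoxide, with inversion in the contraction. C3a (S) comes from prenylation anti to the C2 substituent.

Key step: step 7

Assumption: the (R,R)-salen manganese catalyst is taken to attack the chromene diacetate with the facial sense established for 2,2-dimethyl-2H-chromenes, giving the (3R,4R)-epoxide; if the sense proves opposite, the (S,S)-catalyst is used.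

**Route**

Step 1
Reactants: 1 phloroglucinol (benzene-1,3,5-triol); 2 isobutyryl chloride (2-methylpropanoyl chloride)
Product: 3 2-methyl-1-(2,4,6-trihydroxyphenyl)propan-1-one (phlorisobutyrophenone)
Conditions: AlCl3 (3 equiv), PhNO2, 60 °C; then ice, aq. HCl
Reagents that add atoms: isobutyryl chloride 2, CC(C)C(=O)Cl
Why: Friedel–Crafts acylation of the symmetric, highly activated triol should stop after one acyl group because the chelated aryl ketone is deactivated; no stereocenter is formed.

Step 2
Reactants: 3 2-methyl-1-(2,4,6-trihydroxyphenyl)propan-1-one; 4 3-chloro-3-methylbut-1-yne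
Product: 5 1-[2,6-dihydroxy-4-(2-methylbut-3-yn-2-yloxy)phenyl]-2-methylpropan-1-one
Conditions: K2CO3 (1.1 equiv), KI (cat.), CuI (cat.), acetone, 50 °C
Reagents that add atoms: 3-chloro-3-methylbut-1-yne 4, CC(C)(Cl)C#C
Why: Copper-assisted Williamson-type O-propargylation: with one equivalent of base only the para hydroxyl is ionised and alkylated, since it is the most acidic and the only one not hydrogen-bonded to the ketone.

Step 3
Reactants: 5 1-[2,6-dihydroxy-4-(2-methylbut-3-yn-2-yloxy)phenyl]-2-methylpropan-1-one
Product: 6 1-(5,7-dihydroxy-2,2-dimethyl-2H-chromen-6-yl)-2-methylpropan-1-one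
Conditions: o-xylene, 140 °C
Reagents that add atoms: none
Why: Aromatic propargyl Claisen rearrangement to the ortho carbon, 1,5-hydrogen shift and oxa-6π electrocyclisation should give the 2,2-dimethyl-2H-chromene; the ether oxygen necessarily becomes the pyran oxygen, which fixes it para to the acyl group.

Step 4
Reactants: 6 1-(5,7-dihydroxy-2,2-dimethyl-2H-chromen-6-yl)-2-methylpropan-1-one
Product: 7 2,2-dimethyl-6-(2-methylpropanoyl)-2H-chromene-5,7-diyl diacetate
Conditions: Ac2O (3 equiv), pyridine, DMAP (cat.), CH2Cl2, rt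
Reagents that add atoms: acetic anhydride, CC(=O)OC(C)=O
Why: DMAP-catalysed acetylation masks both phenols against the oxidant of step 5 and the anhydride of step 7.

Step 5
Reactants: 7 2,2-dimethyl-6-(2-methylpropanoyl)-2H-chromene-5,7-diyl diacetate
Product: 8 (3R,4R)-3,4-epoxy-2,2-dimethyl-6-(2-methylpropanoyl)-3,4-dihydro-2H-chromene-5,7-diyl diacetate
Conditions: [(R,R)-N,N'-bis(3,5-di-tert-butylsalicylidene)cyclohexane-1,2-diaminato]manganese chloride (trivalent manganese, 5 mol %), NMO (5 equiv), mCPBA (2 equiv), CH2Cl2, −78 °C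
Reagents that add atoms: mCPBA, OOC(=O)c1cccc(Cl)c1
Why: Jacobsen epoxidation: cis-configured 2,2-dimethyl-2H-chromenes are the best substrate class for the chiral salen manganese oxo species, and the (R,R)-ligand should deliver oxygen to the face that makes C3 and C4 both R.

Step 6
Reactants: 8 (3R,4R)-3,4-epoxy-2,2-dimethyl-6-(2-methylpropanoyl)-3,4-dihydro-2H-chromene-5,7-diyl diacetate
Product: 9 (3R)-3-hydroxy-2,2-dimethyl-6-(2-methylpropanoyl)-3,4-dihydro-2H-chromene-5,7-diyl diacetate
Conditions: H2 (1 atm), Pd/C, EtOAc, rt
Reagents that add atoms: none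
Why: Hydrogenolysis of a benzylic C–O bond: only C4–O is benzylic (and activated by O1 through the arene), so the epoxide should open there while C3 keeps its oxygen and its R configuration.

Step 7
Reactants: 9 (3R)-3-hydroxy-2,2-dimethyl-6-(2-methylpropanoyl)-3,4-dihydro-2H-chromene-5,7-diyl diacetate
Product: 12 (2S)-2-(2-hydroxypropan-2-yl)-5-(2-methylpropanoyl)-2,3-dihydro-1-benzofuran-4,6-diyl diacetate, via triflate 10 (not isolated), via oxiranium triflate 11 (not isolated)
Conditions: Tf2O (1.2 equiv), 2,6-lutidine (3 equiv), CH2Cl2, −78 °C; then THF–H2O (3:1), −78 °C → rt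
Reagents that add atoms: water, O; trifluoromethanesulfonic anhydride, O=S(=O)(OS(=O)(=O)C(F)(F)F)C(F)(F)F (its triflyl group is present only in 10 and 11)
Why: Triflation of the C3 hydroxyl gives 10, whose pseudo-equatorial C3–O bond lies antiperiplanar to the ring bond O1–C2, so O1 displaces triflate from the rear (3-exo-tet, inversion at C3) to give the arene-fused oxiranium ion 11. Water opens 11 at the tertiary carbon C(CH3)2, the site that best carries positive charge, which breaks the old pyran bond and leaves O1 on the former C3; the six-membered ring thereby becomes the five-membered ring O1–C2–C3–C3a–C7a with the hydroxyisopropyl group already in place. The closest known reaction type is the ring contraction of 3-sulfonyloxy-2,2-dimethylchromanes, 3-sulfonyloxytetrahydropyrans and 2-O-triflyl pyranosides by neighbouring ring-oxygen participation. The only new stereocenter, C2 of the furan, is the old C3 and is fixed by the stereospecific backside attack, so (3R) should become (2S). The step needs oxygen participation to outrun elimination toward the chromene, proton loss from the cation and water attack at the secondary carbon. The hindered base at low temperature, water present during ionisation, the tertiary gem-dimethyl terminus and the two acetates (which twist the ketone out of conjugation and keep O1 nucleophilic) are there to secure this.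

Step 8
Reactants: 12 (2S)-2-(2-hydroxypropan-2-yl)-5-(2-methylpropanoyl)-2,3-dihydro-1-benzofuran-4,6-diyl diacetate
Product: 13 1-[(2S)-4,6-dihydroxy-2-(2-hydroxypropan-2-yl)-2,3-dihydro-1-benzofuran-5-yl]-2-methylpropan-1-one
Conditions: K2CO3 (cat.), MeOH, 0 °C → rt; then aq. NH4Cl
Reagents that add atoms: none
Why: Base-catalysed transesterification of the aryl acetates by methanol should free both phenols while the tertiary alcohol, the ketone and C2 are untouched.

Step 9
Reactants: 13 1-[(2S)-4,6-dihydroxy-2-(2-hydroxypropan-2-yl)-2,3-dihydro-1-benzofuran-5-yl]-2-methylpropan-1-one; 14 1-bromo-3-methylbut-2-ene (prenyl bromide)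
Product: 16 (2S,3aS)-6-hydroxy-2-(2-hydroxypropan-2-yl)-3a,7-bis(3-methylbut-2-en-1-yl)-5-(2-methylpropanoyl)-2,3-dihydro-1-benzofuran-4(3aH)-one (target), via 7-prenyl phenol 15 (not isolated)
Conditions: prenyl bromide (2.2 equiv), aq. KOH (10%), 0 °C
Reagents that add atoms: prenyl bromide 14, CC(C)=CCBr
Why: Alkylative dearomatisation of an acylphloroglucinol (the C-prenylation that turns deoxyhumulones into lupulones): the first equivalent substitutes the only ring C–H (C7), and the second should attack the ring-fusion carbon C3a of the phenoxide, the less encumbered of the two alkyl-bearing positions, from the face anti to the C2 hydroxyisopropyl group (1,3 on the five-membered ring), which sets C3a as S and leaves the enolised triketone.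

**Compound list**

1 | phloroglucinol (benzene-1,3,5-triol) | Oc1cc(O)cc(O)c1 | starting material
2 | isobutyryl chloride | CC(C)C(=O)Cl | starting material
3 | 2-methyl-1-(2,4,6-trihydroxyphenyl)propan-1-one | CC(C)C(=O)c1c(O)cc(O)cc1O | intermediate
4 | 3-chloro-3-methylbut-1-yne | CC(C)(Cl)C#C | starting material
5 | 1-[2,6-dihydroxy-4-(2-methylbut-3-yn-2-yloxy)phenyl]-2-methylpropan-1-one | CC(C)C(=O)c1c(O)cc(OC(C)(C)C#C)cc1O | intermediate
6 | 1-(5,7-dihydroxy-2,2-dimethyl-2H-chromen-6-yl)-2-methylpropan-1-one | CC(C)C(=O)c1c(O)cc2OC(C)(C)C=Cc2c1O | intermediate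
7 | 2,2-dimethyl-6-(2-methylpropanoyl)-2H-chromene-5,7-diyl diacetate | CC(C)C(=O)c1c(OC(C)=O)cc2OC(C)(C)C=Cc2c1OC(C)=O | intermediate
8 | (3R,4R)-3,4-epoxy-2,2-dimethyl-6-(2-methylpropanoyl)-3,4-dihydro-2H-chromene-5,7-diyl diacetate | CC(C)C(=O)c1c(OC(C)=O)cc2OC(C)(C)[C@@H]3O[C@@H]3c2c1OC(C)=O | intermediate
9 | (3R)-3-hydroxy-2,2-dimethyl-6-(2-methylpropanoyl)-3,4-dihydro-2H-chromene-5,7-diyl diacetate | CC(C)C(=O)c1c(OC(C)=O)cc2OC(C)(C)[C@H](O)Cc2c1OC(C)=O | intermediate
10 | (3R)-2,2-dimethyl-6-(2-methylpropanoyl)-3-(trifluoromethanesulfonyloxy)-3,4-dihydro-2H-chromene-5,7-diyl diacetate | CC(C)C(=O)c1c(OC(C)=O)cc2OC(C)(C)[C@H](OS(=O)(=O)C(F)(F)F)Cc2c1OC(C)=O | intermediate (not isolated)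
11 | arene-fused oxiranium ion (O1 bonded to C8a, C2 and the inverted C3 of the former chromane), triflate salt | CC(C)C(=O)c1c(OC(C)=O)cc2c(c1OC(C)=O)C[C@@H]1[O+]2C1(C)C.[O-]S(=O)(=O)C(F)(F)F | intermediate (not isolated)
12 | (2S)-2-(2-hydroxypropan-2-yl)-5-(2-methylpropanoyl)-2,3-dihydro-1-benzofuran-4,6-diyl diacetate | CC(C)C(=O)c1c(OC(C)=O)cc2O[C@H](C(C)(C)O)Cc2c1OC(C)=O | intermediate
13 | 1-[(2S)-4,6-dihydroxy-2-(2-hydroxypropan-2-yl)-2,3-dihydro-1-benzofuran-5-yl]-2-methylpropan-1-one | CC(C)C(=O)c1c(O)cc2O[C@H](C(C)(C)O)Cc2c1O | intermediate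
14 | 1-bromo-3-methylbut-2-ene (prenyl bromide) | CC(C)=CCBr | starting material
15 | 1-[(2S)-4,6-dihydroxy-2-(2-hydroxypropan-2-yl)-7-(3-methylbut-2-en-1-yl)-2,3-dihydro-1-benzofuran-5-yl]-2-methylpropan-1-one | CC(C)C(=O)c1c(O)c(CC=C(C)C)c2O[C@H](C(C)(C)O)Cc2c1O | intermediate (not isolated)
16 | (2S,3aS)-6-hydroxy-2-(2-hydroxypropan-2-yl)-3a,7-bis(3-methylbut-2-en-1-yl)-5-(2-methylpropanoyl)-2,3-dihydro-1-benzofuran-4(3aH)-one | CC(C)=CCC1=C2O[C@H](C(C)(C)O)C[C@]2(CC=C(C)C)C(=O)C(C(=O)C(C)C)=C1O | target

**Totals and risks**

Total step count: 9. Longest linear sequence: 9 steps (from phloroglucinol 1).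

Steps most likely to fail:

1. Step 9. The second prenyl group may go to C7 (geminal dialkylation) or to oxygen instead of C3a, and face selection at C3a by a substituent two atoms away may be incomplete. The fallback sets out from 13 and comes back at 16, and fixes the regiochemistry by sigmatropic delivery. Both phenols are etherified with 4 (CuCl2 cat., DBU, MeCN, 0 °C) to give 1-[(2S)-2-(2-hydroxypropan-2-yl)-4,6-bis(2-methylbut-3-yn-2-yloxy)-2,3-dihydro-1-benzofuran-5-yl]-2-methylpropan-1-one F1. Semihydrogenation (H2, Pd/CaCO3 poisoned by Pb(OAc)2, quinoline, EtOAc) gives the bis(2-methylbut-3-en-2-yl) ether 1-[(2S)-2-(2-hydroxypropan-2-yl)-4,6-bis(2-methylbut-3-en-2-yloxy)-2,3-dihydro-1-benzofuran-5-yl]-2-methylpropan-1-one F2. Heating F2 in toluene (80–110 °C) should trigger two aromatic Claisen rearrangements. The allyl unit on the C6 oxygen can only reach C7 (C5 is acylated) and re-aromatises there as a prenyl group. The unit on the C4 oxygen can only reach C3a, suprafacially and anti to the C2 substituent, and the dienone so formed is the enolised triketone 16.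

2. Step 7. After ionisation, loss of a methyl proton from the cation (or elimination of the triflate toward the conjugated chromene) may outrun capture by water. The fallback sets out from 9 and comes back at 12, separating ring contraction from hydroxyl installation. Triflate 10 is formed and ionised without water (Tf2O, pyridine, CH2Cl2, 0 °C → rt), so the oxiranium ion deliberately loses a proton to give the ring-contracted alkene (2S)-5-(2-methylpropanoyl)-2-(prop-1-en-2-yl)-2,3-dihydro-1-benzofuran-4,6-diyl diacetate F3. Mukaiyama hydration of this 1,1-disubstituted alkene, the only alkene in the molecule (Mn(dpm)3 cat., PhSiH3, O2, i-PrOH, 0 °C), then places the tertiary hydroxyl with Markovnikov selectivity and returns 12.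

3. Step 2. The ambident phloroglucinol anion may be alkylated at ring carbon or at more than one oxygen instead of only at the para oxygen. The fallback sets out from 3 and comes back at 6, replacing etherification and Claisen rearrangement by a condensation. Compound 3 and 3-methylbut-2-enal with ethylenediammonium diacetate (cat.) in toluene at reflux should undergo Knoevenagel condensation at the ring carbon and oxa-6π electrocyclisation to give 6 directly. The closure can also engage a chelated ortho oxygen, so the angular isomer 1-(5,7-dihydroxy-2,2-dimethyl-2H-chromen-8-yl)-2-methylpropan-1-one F4 is expected as well and must be removed by chromatography.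

Further compounds
F1 | step 9 | 1-[(2S)-2-(2-hydroxypropan-2-yl)-4,6-bis(2-methylbut-3-yn-2-yloxy)-2,3-dihydro-1-benzofuran-5-yl]-2-methylpropan-1-one | CC(C)C(=O)c1c(OC(C)(C)C#C)cc2O[C@H](C(C)(C)O)Cc2c1OC(C)(C)C#C
F2 | step 9 | 1-[(2S)-2-(2-hydroxypropan-2-yl)-4,6-bis(2-methylbut-3-en-2-yloxy)-2,3-dihydro-1-benzofuran-5-yl]-2-methylpropan-1-one | CC(C)C(=O)c1c(OC(C)(C)C=C)cc2O[C@H](C(C)(C)O)Cc2c1OC(C)(C)C=C
F3 | step 7 | (2S)-5-(2-methylpropanoyl)-2-(prop-1-en-2-yl)-2,3-dihydro-1-benzofuran-4,6-diyl diacetate | CC(C)C(=O)c1c(OC(C)=O)cc2O[C@H](C(C)=C)Cc2c1OC(C)=O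
F4 | step 2 | 1-(5,7-dihydroxy-2,2-dimethyl-2H-chromen-8-yl)-2-methylpropan-1-one | CC(C)C(=O)c1c(O)cc(O)c2C=CC(C)(C)Oc12
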